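**Retrosynthetic overview**
- Target 19 comes from its tris-MOM ether 18 by mild acid solvolysis in the last step.
- C2 is the β-carbon of the C4 ketone in ring C and carries only ring B. The C2–C1' bond is therefore cut to the flat chromone 12 and arylboronic acid 17, and a chiral rhodium catalyst chooses the face.
- In ring A the geranyl carbon C6 lies between the oxygenated C5 and C7 and para to C8a (the carbon bearing O1). All ring A substituents can thus be placed on a mirror-symmetric resorcinol core with no 6- versus 8-isomer problem: geranyl by ortho-lithiation, O1 by C–H borylation/oxidation, the C4 carbon by ortho-formylation.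
- Ring order: ring A is bought (resorcinol 1), ring C is closed through the O1–C2 bond from an enaminone of acetophenone 10, and ring B (from 13) is attached last.

Key step: step 11

Remark on notation: geranyl means (2E)-3,7-dimethylocta-2,6-dien-1-yl, MOM means methoxymethyl, and (S)-MeO-F12-BIPHEP means (S)-2,2'-bis[bis(3,4,5-trifluorophenyl)phosphino]-6,6'-dimethoxy-1,1'-biphenyl.
Remark on the chemistry: the (S)-antipode of the bisphosphine is assumed, by analogy with additions to cyclic enones, to give 2S; if a pilot run (CD, chiral HPLC) shows 2R, the (R)-antipode is used and nothing else changes.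

**Route**

Step 1
Reactants: 1 resorcinol
Product: 2 1,3-bis(methoxymethoxy)benzene
Conditions: NaH, MOMCl, DMF, 0 °C to rt
Reagents that add atoms: chloromethyl methyl ether COCCl
Why: Williamson-type O-alkylation of both phenoxides installs two MOM ethers, which later direct the ortho-lithiation.

Step 2
Reactants: 2 1,3-bis(methoxymethoxy)benzene; 3 (E)-geranyl bromide
Product: 5 2-geranyl-1,3-bis(methoxymethoxy)benzene, via aryllithium 4 (not isolated)
Conditions: n-BuLi, THF, 0 °C to rt; then CuBr·SMe2 (10 mol%), 3, −78 to 0 °C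
Reagents that add atoms: n-butyllithium [Li]CCCC (lithium of 4)
Why: Directed ortho-metalation at the C–H flanked by both OMOM groups, then copper-catalysed SN2 allylation at the primary carbon of the bromide, should keep the E olefin because no allyl cation or π-allyl metal is involved.

Step 3
Reactants: 5 2-geranyl-1,3-bis(methoxymethoxy)benzene
Product: 7 4-geranyl-3,5-bis(methoxymethoxy)phenol, via arylboronate 6 (not isolated)
Conditions: [Ir(OMe)(cod)]2 (1.5 mol%), 4,4'-di-tert-butyl-2,2'-bipyridine (3 mol%), B2pin2 (1.0 equiv), THF, 60 °C; then aq NaOH, 30% H2O2, THF, 0 °C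
Reagents that add atoms: bis(pinacolato)diboron CC1(C)OB(OC1(C)C)B1OC(C)(C)C(C)(C)O1 (boron of 6); hydrogen peroxide OO (oxygen of 7)
Why: Sterically controlled iridium-catalysed aromatic C–H borylation should take the only ring C–H without an ortho substituent (para to geranyl), and basic peroxide oxidation of the boronate (aryl shift from boron to oxygen) gives the phenol without epoxidising the isolated olefins.

Step 4
Reactants: 7 4-geranyl-3,5-bis(methoxymethoxy)phenol
Product: 8 5-geranyl-2-hydroxy-4,6-bis(methoxymethoxy)benzaldehyde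
Conditions: MgCl2, Et3N, (CH2O)n, MeCN, reflux; cold aq citric acid work-up
Reagents that add atoms: formaldehyde (as paraformaldehyde) C=O
Why: Casnati–Skattebøl ortho-formylation: the magnesium phenoxide delivers formaldehyde to an ortho carbon and a second formaldehyde oxidises the hydroxymethyl intermediate; the two ortho sites are equivalent and the para site is blocked, so one aldehyde is expected.

Step 5
Reactants: 8 5-geranyl-2-hydroxy-4,6-bis(methoxymethoxy)benzaldehyde
Product: 9 rac-1-[5-geranyl-2-hydroxy-4,6-bis(methoxymethoxy)phenyl]ethanol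
Conditions: MeMgBr (3 equiv), THF, −20 to 0 °C; aq NH4Cl; used crude
Reagents that add atoms: methylmagnesium bromide C[Mg]Br
Why: Grignard 1,2-addition to the aldehyde after the first equivalent deprotonates the phenol; the new carbinol centre forms as a racemate and is removed in step 6.

Step 6
Reactants: 9 rac-1-[5-geranyl-2-hydroxy-4,6-bis(methoxymethoxy)phenyl]ethanol
Product: 10 1-[5-geranyl-2-hydroxy-4,6-bis(methoxymethoxy)phenyl]ethanone
Conditions: activated MnO2 (excess), CH2Cl2, rt
Reagents that add atoms: none
Why: Heterogeneous MnO2 oxidation of a benzylic alcohol under neutral conditions should give the hydrogen-bonded ortho-hydroxyacetophenone and leave the MOM ethers and olefins untouched.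

Step 7
Reactants: 10 1-[5-geranyl-2-hydroxy-4,6-bis(methoxymethoxy)phenyl]ethanone
Product: 11 (E)-3-(dimethylamino)-1-[5-geranyl-2-hydroxy-4,6-bis(methoxymethoxy)phenyl]prop-2-en-1-one
Conditions: DMF dimethyl acetal (3 equiv), toluene, 90 °C; used crude
Reagents that add atoms: N,N-dimethylformamide dimethyl acetal COC(OC)N(C)C
Why: Condensation of the methyl ketone with the amide acetal (enaminone formation) supplies the C2 carbon of ring C; the chelated phenol should resist O-methylation.

Step 8
Reactants: 11 (E)-3-(dimethylamino)-1-[5-geranyl-2-hydroxy-4,6-bis(methoxymethoxy)phenyl]prop-2-en-1-one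
Product: 12 6-geranyl-5,7-bis(methoxymethoxy)-4H-chromen-4-one
Conditions: SiO2, AcOH (2 equiv), CH2Cl2, 35 °C
Reagents that add atoms: none
Why: Intramolecular oxa-Michael addition of the phenol to the enaminone β-carbon and loss of dimethylamine (6-endo addition–elimination) closes ring C through the O1–C2 bond; the weak buffered acid should spare the MOM ethers and the geranyl chain.

Step 9
Reactants: 13 5-bromo-2-methoxyphenol
Product: 14 4-bromo-1-methoxy-2-(methoxymethoxy)benzene
Conditions: NaH, MOMCl, THF/DMF, 0 °C to rt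
Reagents that add atoms: chloromethyl methyl ether COCCl
Why: Williamson-type O-alkylation masks the ring B phenol so that no phenoxide is present in the lithiation or in the rhodium step.

Step 10
Reactants: 14 4-bromo-1-methoxy-2-(methoxymethoxy)benzene
Product: 17 [4-methoxy-3-(methoxymethoxy)phenyl]boronic acid, via aryllithium 15 (not isolated), via lithium aryltriisopropoxyborate 16 (not isolated)
Conditions: n-BuLi, THF, −78 °C; B(OiPr)3, −78 °C to rt; H2O, extraction at pH 6–7
Reagents that add atoms: n-butyllithium [Li]CCCC (lithium of 15 and 16); triisopropyl borate CC(C)OB(OC(C)C)OC(C)C; water O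
Why: Bromine–lithium exchange followed by borylation of the aryllithium and near-neutral hydrolysis of the borate gives the boronic acid with the MOM ether intact.

Step 11
Reactants: 12 6-geranyl-5,7-bis(methoxymethoxy)-4H-chromen-4-one; 17 [4-methoxy-3-(methoxymethoxy)phenyl]boronic acid
Product: 18 (2S)-6-geranyl-2-[4-methoxy-3-(methoxymethoxy)phenyl]-5,7-bis(methoxymethoxy)chroman-4-one
Conditions: [Rh(OH)(cod)]2 (2.5 mol%), (S)-MeO-F12-BIPHEP (5.5 mol%), 17 (3 equiv), CH2Cl2/H2O (10:1), 35 °C, no added base
Reagents that add atoms: none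
Why: The aryl group of 17 transmetalates from boron to the hydroxo complex of monovalent rhodium, the C2=C3 bond of 12 binds and inserts into the aryl–rhodium bond to give an oxa-π-allyl rhodium enolate, and water protonates it to release 18 and regenerate Rh–OH. The closest known reaction is the Hayashi–Miyaura-type asymmetric 1,4-addition of arylboronic acids to chromone itself with electron-poor biaryl bisphosphine or chiral diene rhodium catalysts, giving 2-arylchroman-4-ones. No ring is closed, since ring C is already in place; only the C2–C1' bond forms. The C2 stereocentre is set by the chiral ligand alone, which shields one face of the planar, achiral chromone, and the 2S sense is to be confirmed by CD and chiral HPLC. The step needs 1,4- over 1,2-addition and chemoselectivity against the geranyl olefins; the unhindered conjugated C2=C3 bond, the C4 carbonyl flanked by the 5-OMOM group, and isolated trisubstituted olefins that do not insert aryl–rhodium should secure this. With all phenols masked and no base added, no phenoxide can open 18 to a chalcone, so the new centre should not erode; the donor-rich enone may need the higher loading given.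

Step 12
Reactants: 18 (2S)-6-geranyl-2-[4-methoxy-3-(methoxymethoxy)phenyl]-5,7-bis(methoxymethoxy)chroman-4-one
Product: 19 (2S)-6-geranyl-5,7-dihydroxy-2-(3-hydroxy-4-methoxyphenyl)chroman-4-one
Conditions: conc. HCl (to about 1 M), MeOH/THF, rt, monitored and stopped at full conversion
Reagents that add atoms: none
Why: Acid-catalysed acetal solvolysis transfers the three methoxymethyl groups to methanol; at room temperature and without base, ring opening to the chalcone (racemisation of C2) and cation–olefin cyclisation of the geranyl chain onto the 5- or 7-OH should both be avoided.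

**Compound list**
1 | resorcinol | Oc1cccc(O)c1 | starting material
2 | 1,3-bis(methoxymethoxy)benzene | COCOc1cccc(OCOC)c1 | intermediate
3 | (E)-geranyl bromide, (2E)-1-bromo-3,7-dimethylocta-2,6-diene | BrC/C=C(\C)CCC=C(C)C | starting material
4 | 2-lithio-1,3-bis(methoxymethoxy)benzene | [Li]c1c(OCOC)cccc1OCOC | intermediate
5 | 2-geranyl-1,3-bis(methoxymethoxy)benzene | COCOc1cccc(OCOC)c1C/C=C(\C)CCC=C(C)C | intermediate
6 | 2-[4-geranyl-3,5-bis(methoxymethoxy)phenyl]-4,4,5,5-tetramethyl-1,3,2-dioxaborolane | COCOc1cc(B2OC(C)(C)C(C)(C)O2)cc(OCOC)c1C/C=C(\C)CCC=C(C)C | intermediate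
7 | 4-geranyl-3,5-bis(methoxymethoxy)phenol | COCOc1cc(O)cc(OCOC)c1C/C=C(\C)CCC=C(C)C | intermediate
8 | 5-geranyl-2-hydroxy-4,6-bis(methoxymethoxy)benzaldehyde | O=Cc1c(O)cc(OCOC)c(C/C=C(\C)CCC=C(C)C)c1OCOC | intermediate
9 | rac-1-[5-geranyl-2-hydroxy-4,6-bis(methoxymethoxy)phenyl]ethanol | CC(O)c1c(O)cc(OCOC)c(C/C=C(\C)CCC=C(C)C)c1OCOC | intermediate
10 | 1-[5-geranyl-2-hydroxy-4,6-bis(methoxymethoxy)phenyl]ethanone | CC(=O)c1c(O)cc(OCOC)c(C/C=C(\C)CCC=C(C)C)c1OCOC | intermediate
11 | (E)-3-(dimethylamino)-1-[5-geranyl-2-hydroxy-4,6-bis(methoxymethoxy)phenyl]prop-2-en-1-one | CN(C)/C=C/C(=O)c1c(O)cc(OCOC)c(C/C=C(\C)CCC=C(C)C)c1OCOC | intermediate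
12 | 6-geranyl-5,7-bis(methoxymethoxy)-4H-chromen-4-one | O=c1ccoc2cc(OCOC)c(C/C=C(\C)CCC=C(C)C)c(OCOC)c12 | intermediate
13 | 5-bromo-2-methoxyphenol | COc1ccc(Br)cc1O | starting material
14 | 4-bromo-1-methoxy-2-(methoxymethoxy)benzene | COCOc1cc(Br)ccc1OC | intermediate
15 | [4-methoxy-3-(methoxymethoxy)phenyl]lithium | [Li]c1ccc(OC)c(OCOC)c1 | intermediate
16 | lithium triisopropoxy[4-methoxy-3-(methoxymethoxy)phenyl]borate | [Li+].CC(C)O[B-](OC(C)C)(OC(C)C)c1ccc(OC)c(OCOC)c1 | intermediate
17 | [4-methoxy-3-(methoxymethoxy)phenyl]boronic acid | COCOc1cc(B(O)O)ccc1OC | intermediate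
18 | (2S)-6-geranyl-2-[4-methoxy-3-(methoxymethoxy)phenyl]-5,7-bis(methoxymethoxy)chroman-4-one | COc1ccc([C@@H]2CC(=O)c3c(cc(OCOC)c(C/C=C(\C)CCC=C(C)C)c3OCOC)O2)cc1OCOC | intermediate
19 | (2S)-6-geranyl-5,7-dihydroxy-2-(3-hydroxy-4-methoxyphenyl)chroman-4-one | COc1ccc([C@@H]2CC(=O)c3c(cc(O)c(C/C=C(\C)CCC=C(C)C)c3O)O2)cc1O | target

**Step count**
Total: 12 steps. Longest linear sequence: 10 steps (steps 1–8, 11, 12 from resorcinol); the boronic acid branch has 2 steps (steps 9, 10).

**Three steps most likely to fail**

Step 11. Insertion of the donor-rich, 5-alkoxy-substituted chromone into the aryl–rhodium bond may be slow. Protodeboronation of the electron-rich boronic acid could then outpace the conjugate addition, or the facial selectivity could be insufficient. The fallback sets out from acetophenone 10 and bromide 14 and returns at 18. Bromide 14 would be lithiated (n-BuLi, THF, −78 °C, through 15) and formylated with DMF to give 4-methoxy-3-(methoxymethoxy)benzaldehyde F1. Claisen–Schmidt condensation of 10 with F1 (KOH, EtOH, rt) should give (E)-1-[5-geranyl-2-hydroxy-4,6-bis(methoxymethoxy)phenyl]-3-[4-methoxy-3-(methoxymethoxy)phenyl]prop-2-en-1-one F2. Buffered intramolecular oxa-Michael cyclisation through the free 2'-hydroxyl (NaOAc, EtOH, reflux) should then give the racemic flavanone rac-6-geranyl-2-[4-methoxy-3-(methoxymethoxy)phenyl]-5,7-bis(methoxymethoxy)chroman-4-one F3. Preparative chiral HPLC on a polysaccharide carbamate phase would separate 18 from the (2R)-enantiomer F4, which can be returned to the NaOAc equilibration and separated again.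

Step 3. The iridium boryl species may hydroborate or borylate the geranyl olefins or their allylic positions and so divert material from aromatic C–H borylation. The fallback sets out from 2 and returns at 7. The olefin-free arene 2 would be borylated under the same iridium conditions at its only unhindered C–H (meta to both OMOM groups) to give 2-[3,5-bis(methoxymethoxy)phenyl]-4,4,5,5-tetramethyl-1,3,2-dioxaborolane F5, and oxidised (aq NaOH, H2O2) to 3,5-bis(methoxymethoxy)phenol F6. Silylation (TIPSCl, imidazole, DMF) would give [3,5-bis(methoxymethoxy)phenoxy]triisopropylsilane F7. Directed ortho-lithiation between the two OMOM groups (n-BuLi, THF, 0 °C; the bulky silyl ether is a poor director) would give [3,5-bis(methoxymethoxy)-4-lithiophenoxy]triisopropylsilane F8. Copper-catalysed allylation with 3 would give [4-geranyl-3,5-bis(methoxymethoxy)phenoxy]triisopropylsilane F9, and TBAF in THF would release phenol 7.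

Step 6. The ortho-hydroxybenzylic alcohol 9 may ionise to an ortho-quinone methide, or the electron-rich phenol ring may be degraded oxidatively, before the alcohol is oxidised. The fallback sets out from phenol 7 and returns at 10; it replaces steps 4 to 6 with a directed acylation. Phenol 7 would be protected with ethyl vinyl ether (pyridinium p-toluenesulfonate, CH2Cl2) as 1-(1-ethoxyethoxy)-4-geranyl-3,5-bis(methoxymethoxy)benzene F10. Ortho-lithiation between the two acetal oxygens (n-BuLi, THF, −20 to 0 °C; the two open sites are equivalent) would give 2-lithio-1-(1-ethoxyethoxy)-4-geranyl-3,5-bis(methoxymethoxy)benzene F11. Acylation with N-methoxy-N-methylacetamide would give 1-[2-(1-ethoxyethoxy)-5-geranyl-4,6-bis(methoxymethoxy)phenyl]ethanone F12. Selective removal of the far more labile ethoxyethyl acetal (pyridinium p-toluenesulfonate, MeOH, rt) would give acetophenone 10.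

**Further compounds**
F1 | step 11 | 4-methoxy-3-(methoxymethoxy)benzaldehyde | COCOc1cc(C=O)ccc1OC
F2 | step 11 | (E)-1-[5-geranyl-2-hydroxy-4,6-bis(methoxymethoxy)phenyl]-3-[4-methoxy-3-(methoxymethoxy)phenyl]prop-2-en-1-one | COCOc1cc(/C=C/C(=O)c2c(O)cc(OCOC)c(C/C=C(\C)CCC=C(C)C)c2OCOC)ccc1OC
F3 | step 11 | rac-6-geranyl-2-[4-methoxy-3-(methoxymethoxy)phenyl]-5,7-bis(methoxymethoxy)chroman-4-one | COc1ccc(C2CC(=O)c3c(cc(OCOC)c(C/C=C(\C)CCC=C(C)C)c3OCOC)O2)cc1OCOC
F4 | step 11 | (2R)-6-geranyl-2-[4-methoxy-3-(methoxymethoxy)phenyl]-5,7-bis(methoxymethoxy)chroman-4-one | COc1ccc([C@H]2CC(=O)c3c(cc(OCOC)c(C/C=C(\C)CCC=C(C)C)c3OCOC)O2)cc1OCOC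
F5 | step 3 | 2-[3,5-bis(methoxymethoxy)phenyl]-4,4,5,5-tetramethyl-1,3,2-dioxaborolane | COCOc1cc(OCOC)cc(B2OC(C)(C)C(C)(C)O2)c1
F6 | step 3 | 3,5-bis(methoxymethoxy)phenol | COCOc1cc(O)cc(OCOC)c1
F7 | step 3 | [3,5-bis(methoxymethoxy)phenoxy]triisopropylsilane | COCOc1cc(O[Si](C(C)C)(C(C)C)C(C)C)cc(OCOC)c1
F8 | step 3 | [3,5-bis(methoxymethoxy)-4-lithiophenoxy]triisopropylsilane | [Li]c1c(OCOC)cc(O[Si](C(C)C)(C(C)C)C(C)C)cc1OCOC
F9 | step 3 | [4-geranyl-3,5-bis(methoxymethoxy)phenoxy]triisopropylsilane | COCOc1cc(O[Si](C(C)C)(C(C)C)C(C)C)cc(OCOC)c1C/C=C(\C)CCC=C(C)C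
F10 | step 6 | 1-(1-ethoxyethoxy)-4-geranyl-3,5-bis(methoxymethoxy)benzene | CCOC(C)Oc1cc(OCOC)c(C/C=C(\C)CCC=C(C)C)c(OCOC)c1
F11 | step 6 | 2-lithio-1-(1-ethoxyethoxy)-4-geranyl-3,5-bis(methoxymethoxy)benzene | CCOC(C)Oc1c([Li])c(OCOC)c(C/C=C(\C)CCC=C(C)C)c(OCOC)c1
F12 | step 6 | 1-[2-(1-ethoxyethoxy)-5-geranyl-4,6-bis(methoxymethoxy)phenyl]ethanone | CCOC(C)Oc1cc(OCOC)c(C/C=C(\C)CCC=C(C)C)c(OCOC)c1C(C)=O
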